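All runs are simulated with constants of no real substance; scatter was added.

Cedar turned a partner dose of 0.470 of the charge into 4.65% of target on average, and my reckoning for this flask hangs on that pair of readings.

all flasks: starting material 0.0010 M; free catalyst 40 µM

| flask | second substrate | partner | remark | time |
|---|---|---|---|---|
| cedar | 1 mM | 0.47 mM (fed, over 50 s) | run made earlier; the fed solution adds 0.25 times the starting volume |  |
| maple | 1 mM | 1.9 mM (fed, over 50 s) | run made earlier; the fed solution adds 0.25 times the starting volume |  |
| flask | 1.00 mM | 0.950 mM (fed, over 50 s) | the fed solution adds 0.25 times the starting volume | 80 min |

| run | time / min | starting material / % | target / % |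
|---|---|---|---|
| cedar | 12.0 | 94.6 | 4.8 |
| cedar | 25.0 | 94.4 | 4.4 |
| cedar | 40.0 | 93.7 | 4.8 |
| cedar | 50.0 | 94.7 | 4.6 |
| maple | 6.00 | 25.0 | 74.8 |
| maple | 15.0 | 13.9 | 86.1 |
| maple | 30.0 | 11.8 | 89.0 |
| maple | 50.0 | 10.1 | 90.1 |

(each reading ± 0.3 percentage points)

- the state of affairs at 80 min: stopped, and by what, or still going (the partner has run out first / no working catalyst is left / forward and back rates have come level / it is still moving / all of the starting material has reacted)
- share of the starting material used up at 80 min
- target at 80 min, in percent of the starting material charged

- every charge counts on the volume at the start, and the solution that is fed holds the whole dose
- the numbers in the tables scatter with a standard deviation of 0.3 percentage points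
- steps thought possible: partner + catalyst intermediate B -> free catalyst + second product; second substrate + free catalyst <-> catalyst intermediate B; starting material + free catalyst <-> catalyst intermediate A; partner + catalyst intermediate A -> free catalyst + target
- the reaction counts as stopped when no species that holds the starting material changes by six tenths of a point or more over the second half of the time

Free catalyst binds starting material as catalyst intermediate A or second substrate as catalyst intermediate B, and partner clears either one, giving target or second product. Each turnover seems to cost one partner: maple's 1.90 of partner matches a full charge of second substrate plus 90.1% of target.

I divided the fractional loss rate of second substrate by that of starting material. If both intermediates stay near their binding balance, free catalyst, partner and time cancel, leaving the selectivity factor S, ln(share of second substrate left) over ln(share of starting material left).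

Which inputs mattered? Feed time and the time allowed drop out of S, and cedar's target was already flat at 12.0 min. The catalyst is 4.00% of the charge, so what it holds opens a small gap between conversion and target. Cedar's small target share does matter: the scatter of its mean, 0.15 percentage points, moves S by about 3.23%.

Cedar's readings gave S = 11.6. In the flask, partner at 0.950 of the charge leaves second substrate exceeding target by 0.0500. With S, that gave target 13.6% and second substrate left 18.6%, with partner as limiting reagent. Cedar's scatter is worth about 0.29 points on that target.

The forecast said the partner has run out first, with 14.2% converted and 13.6% target (“The reaction stops because partner runs out.”), beside my 13.6%.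

In the flask at 80.0 min, the partner has run out first, with 0% of its partner left, 15.3% converted and 14.3% target.

    partner + catalyst intermediate B → free catalyst + second product (k = 8700 M⁻¹ s⁻¹)
    second substrate + free catalyst ⇌ catalyst intermediate B (K = 810 M⁻¹, k = 7100 M⁻¹ s⁻¹)
    starting material + free catalyst ⇌ catalyst intermediate A (K = 600 M⁻¹, k = 4700 M⁻¹ s⁻¹)
    partner + catalyst intermediate A → free catalyst + target (k = 980 M⁻¹ s⁻¹)

The flask's conversion stood at 15.3% partly because two things acted together: second substrate bound free catalyst, both ways, and catalyst intermediate A fell back to starting material and free catalyst. In the same run, taking away the first gave 94.9% converted, and taking away the second gave 73.8%. With starting material at 0.0040 M, 4.00 times the second substrate, S and the partner balance give 8.12% target; that neighbour flask gave 8.55%, with 9.14% converted.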